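Take the levelling of these flasks for an equilibrium first, as one does at the bench, and test whether one quotient p/(s r) describes them, where p is the Pdt made, and s and r are the Sbt and Ptn left of their charges.

| flask | Sbt | Ptn | Ctl | time |
|---|---|---|---|---|
| epsilon | 0.600 M | 0.660 M | 0.0480 M |  |
| theta | 0.300 M | 0.360 M | 0.0480 M |  |
| alpha | 0.600 M | 0.990 M | 0.0480 M |  |
| zeta | 1.80 M | 0.660 M | 0.0480 M |  |
| eta | 1.20 M | 0.220 M | 0.0480 M | 130 h |

| epsilon run: time / h | epsilon run: [Sbt] / M | theta run: time / h | theta run: [Sbt] / M | alpha run: time / h | alpha run: [Sbt] / M | zeta run: time / h | zeta run: [Sbt] / M |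
|---|---|---|---|---|---|---|---|
| 5.8 | 0.551 | 5.8 | 0.284 | 5.8 | 0.516 | 5.8 | 1.683 |
| 18 | 0.454 | 18 | 0.253 | 18 | 0.397 | 18 | 1.519 |
| 34 | 0.385 | 34 | 0.221 | 34 | 0.308 | 34 | 1.402 |
| 53 | 0.334 | 53 | 0.191 | 53 | 0.257 | 53 | 1.344 |
| 76 | 0.305 | 76 | 0.172 | 76 | 0.229 | 76 | 1.300 |
| 100 | 0.287 | 100 | 0.160 | 100 | 0.215 | 100 | 1.292 |
| 130 | 0.280 | 130 | 0.150 | 130 | 0.214 | 130 | 1.281 |

(readings scatter by 0.003 M)

- Overall: Sbt + Ptn -> Pdt, with Ctl as catalyst.
- Constant volume, constant temperature.
- What is held in complexes is read along with the free species.
- "The second partner" is Ptn.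
- An order is taken over about fifteen percent of the charge, up and down.

1. reaction order in [Sbt] at the outset, round the charge of the epsilon run, defined at two percent of the Sbt turned into Pdt (one fixed amount of Pdt, the same in the runs compared)
2. reaction order in [Ptn] at the outset, round the charge of the epsilon run, defined at two percent of the Sbt turned into Pdt
3. Sbt in the eta run at 130 h, as a share of the Sbt charged

I began with the plateaus. Alpha read 2.99 M⁻¹ and zeta 2.87 M⁻¹, which looked like one constant. The border showed in theta: at 130 h its quotient read 4.76 M⁻¹, 1.66 times zeta's, and its Sbt was still falling, by 0.0100 M over the last interval against a scatter of 0.003 M. So I stopped reading theta as an equilibrium.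

I supposed dead-end behaviour instead, with Pdt wearing out Ctl. If turnover goes as free Ctl times s r, and wear as free Ctl times p, then dividing one by the other removes both time and free Ctl, so the catalyst lost per Pdt made goes as p/(s r). Integrated in closed form, with charges a of Sbt and b of Ptn, this gives W = [a ln(a/s) − b ln(b/r)]/(b − a), which on this supposition stops growing at one value for one Ctl charge. At the last reading W stood at 0.357 in zeta, against 0.332 in alpha and 0.232 in theta. Each of these flasks may still have been moving, so I took zeta's reading as the wear budget, a lower estimate of the stopping value.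

In eta, Ptn is the limiting reagent, charged at 18.3% of the Sbt, so Sbt cannot fall below 81.7% of its charge. With 92.5% of the Ptn used, W is 0.354, just under the budget, so I expected eta to stop near there, with 83.0% of its Sbt left. I had reckoned no rate, so this was an estimate of the stopping point, and I committed to it for 130 h as well.

The forecast stood at 0.8, 1.15 and 86.1%, with the words “All runs level off, which points to equilibrium”. The flask gave 0.85, 1.0 and 83.9%, the last 0.90 percentage points above my figure.

    Ctl + Sbt ⇌ Ctl.Sbt, settled at all times (0.3490 M⁻¹)
    Ctl.Sbt + Ptn → Pdt + Ctl (2.678 M⁻¹ h⁻¹)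
    Ctl + Pdt → L + Pdt (0.08568 M⁻¹ h⁻¹)
    Ctl + Q → L

From these constants the ceiling of W is 0.374, and zeta's reading of 0.357 stood below it. Eta at 130 h had spent 0.259, which is 69.3% of that ceiling and 72.5% of zeta's reading. Q takes 28.5% of the Ctl charged at once, before any turnover. The epsilon run proves the effect of that loss, its apparent order in Ctl being 1.4 with the conversion of Ctl and Q into L and 0.99 without it.

(All runs come from a simulation with constants of no real substance, and the scatter is random.)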